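**Strategy.** The route rests on disconnecting the C6–C7 bond (germacrane numbering), which joins the ten-membered carbocycle to the β-carbon of the γ-lactone. The feature exploited is the homoallylic alcohol array C13=C11–C7–C6–O6 that straddles both rings: it is the retron of a γ-selective allylmetal addition. The precursor is an open-chain (5S)-3-(bromomethyl)butenolide whose C8 side chain ends in a trans-4,5-epoxy aldehyde (C6). One intramolecular Nozaki–Hiyama allylation closes the carbocycle (butenolide and oxirane already in place), creates C6 and C7, and unveils the exocyclic methylene. The chain is built by two propargylation/carboalumination cycles; bis-acetylation finishes the synthesis.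

Key step: step 14

Remark (numbering): C1–C10 form the carbocycle (C1=C10 olefin, O at C2 and C6, oxirane C4–C5, lactone fusion C7/C8); C11 is the lactone α-carbon, C12 the carbonyl, C13 the exocyclic CH2; C14 is the methyl on C10 and C15 the methyl on C4.

Remark (assumption): the (S)-phosphoric acid in steps 1 and 5 is taken to direct Si-face addition, giving the S carbinols; should the sense prove opposite, the (R)-catalyst is used.

Remark (design): crotonaldehyde supplies C7 and C8; its propenyl terminus is a sacrificial olefin that leaves as propene in step 11.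

**Step 1**
Reactants: 1 (E)-but-2-enal; 2 allenylboronic acid pinacol ester
Product: 3 (4S,5E)-hept-5-en-1-yn-4-ol
Conditions: (S)-3,3′-bis(2,4,6-triisopropylphenyl)-1,1′-binaphthyl-2,2′-diyl hydrogen phosphate (10 mol %), 4 Å MS, toluene, −20 °C; aqueous work-up
Reagents that add atoms: none
Why: Chiral phosphoric acid-catalysed aldehyde propargylation with an allenylboronate: the acid activates the boronate and the SE2′ addition runs through a closed six-membered chair transition state on the Si face of the enal, which should set C8 as S and give only the homopropargylic 1,2-adduct.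

**Step 2**
Reactants: 3 (4S,5E)-hept-5-en-1-yn-4-ol
Product: 4 (4S,5E)-4-[(4-methoxybenzyl)oxy]hept-5-en-1-yne
Conditions: NaH, 4-methoxybenzyl chloride, Bu4NI (cat.), THF–DMF, 0 °C to rt
Reagents that add atoms: 4-methoxybenzyl chloride COc1ccc(CCl)cc1
Why: Williamson etherification of the sodium alkoxide; the ether masks O8 through the organoaluminium steps and is later removable oxidatively without touching silyl ethers.

**Step 3**
Reactants: 4 (4S,5E)-4-[(4-methoxybenzyl)oxy]hept-5-en-1-yne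
Product: 6 (2E,5S,6E)-5-[(4-methoxybenzyl)oxy]-3-methylocta-2,6-dien-1-ol, via alkenylalane 5 (not isolated)
Conditions: Me3Al, Cp2ZrCl2 (0.3 equiv), CH2Cl2, 0 °C to rt; then (CH2O)n, 0 °C to rt; Rochelle salt work-up
Reagents that add atoms: trimethylaluminium C[Al](C)C; paraformaldehyde (as formaldehyde) C=O
Why: Zirconium-catalysed (Negishi) carboalumination adds methyl and aluminium syn across the terminal alkyne with methyl on the internal carbon C10, and the alkenylalane is hydroxymethylated by formaldehyde with retention, which fixes the (E)-C1=C10 olefin and introduces C14 and C2.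

**Step 4**
Reactants: 6 (2E,5S,6E)-5-[(4-methoxybenzyl)oxy]-3-methylocta-2,6-dien-1-ol
Product: 7 (2E,5S,6E)-5-[(4-methoxybenzyl)oxy]-3-methylocta-2,6-dienal
Conditions: MnO2, CH2Cl2, rt
Reagents that add atoms: none
Why: Chemoselective allylic oxidation with MnO2 should give the (E)-enal without isomerisation; the ethers and the isolated olefin are inert.

**Step 5**
Reactants: 7 (2E,5S,6E)-5-[(4-methoxybenzyl)oxy]-3-methylocta-2,6-dienal; 2 allenylboronic acid pinacol ester
Product: 8 (4S,5E,8S,9E)-8-[(4-methoxybenzyl)oxy]-6-methylundeca-5,9-dien-1-yn-4-ol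
Conditions: (S)-3,3′-bis(2,4,6-triisopropylphenyl)-1,1′-binaphthyl-2,2′-diyl hydrogen phosphate (10 mol %), 4 Å MS, toluene, −20 to 0 °C; aqueous work-up
Reagents that add atoms: none
Why: Second chiral phosphoric acid-catalysed propargylation, catalyst-controlled because C8 is remote: Si-face addition to the β,β-disubstituted enal should set C2 as S and installs C3–C5.

**Step 6**
Reactants: 8 (4S,5E,8S,9E)-8-[(4-methoxybenzyl)oxy]-6-methylundeca-5,9-dien-1-yn-4-ol
Product: 10 (2E,5S,6E,9S,10E)-9-[(4-methoxybenzyl)oxy]-3,7-dimethyldodeca-2,6,10-triene-1,5-diol, via alkenylalane 9 (not isolated)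
Conditions: Me3Al (4 equiv), Cp2ZrCl2 (0.5 equiv), CH2Cl2, 0 °C to rt; then (CH2O)n, 0 °C to rt; Rochelle salt work-up
Reagents that add atoms: trimethylaluminium C[Al](C)C; paraformaldehyde (as formaldehyde) C=O
Why: Second Negishi carboalumination, run on the aluminium alkoxide of the homopropargylic alcohol and followed by formaldehyde trapping: syn methyl-alumination fixes the (E)-C4=C5 olefin and adds C15 and C6.

**Step 7**
Reactants: 10 (2E,5S,6E,9S,10E)-9-[(4-methoxybenzyl)oxy]-3,7-dimethyldodeca-2,6,10-triene-1,5-diol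
Product: 11 (2S,3E,6S,7E)-1-[(2R,3R)-3-(hydroxymethyl)-2-methyloxiran-2-yl]-6-[(4-methoxybenzyl)oxy]-4-methylnona-3,7-dien-2-ol
Conditions: Ti(OiPr)4 (cat.), D-(−)-diethyl tartrate, t-BuOOH, 4 Å MS, CH2Cl2, −20 °C
Reagents that add atoms: tert-butyl hydroperoxide CC(C)(C)OO
Why: Sharpless asymmetric epoxidation: the primary allylic alcohol binds titanium and the (E)-trisubstituted olefin is epoxidised from the face set by D-(−)-tartrate, giving the 4R,5R trans-oxirane, whereas the secondary allylic C2 carbinol (olefin with a cis methyl) and the ether-flanked olefin should react far more slowly.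

**Step 8**
Reactants: 11 (2S,3E,6S,7E)-1-[(2R,3R)-3-(hydroxymethyl)-2-methyloxiran-2-yl]-6-[(4-methoxybenzyl)oxy]-4-methylnona-3,7-dien-2-ol
Product: 12 (2R,3R)-2-methyl-2-[(2S,3E,6S,7E)-6-[(4-methoxybenzyl)oxy]-4-methyl-2-(triethylsilyloxy)nona-3,7-dien-1-yl]-3-[(triethylsilyloxy)methyl]oxirane
Conditions: Et3SiCl, imidazole, DMF, 0 °C
Reagents that add atoms: chlorotriethylsilane CC[Si](Cl)(CC)CC
Why: Silylation of both hydroxyls (silyl ether formation) so that O8 alone can be unveiled and acylated.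

**Step 9**
Reactants: 12 (2R,3R)-2-methyl-2-[(2S,3E,6S,7E)-6-[(4-methoxybenzyl)oxy]-4-methyl-2-(triethylsilyloxy)nona-3,7-dien-1-yl]-3-[(triethylsilyloxy)methyl]oxirane
Product: 13 (2E,4S,6E,8S)-6-methyl-9-[(2R,3R)-2-methyl-3-[(triethylsilyloxy)methyl]oxiran-2-yl]-8-(triethylsilyloxy)nona-2,6-dien-4-ol
Conditions: DDQ, CH2Cl2–pH 7 buffer, 0 °C
Reagents that add atoms: none
Why: Oxidative cleavage of the 4-methoxybenzyl ether by DDQ (hydride abstraction, then hydrolysis of the oxocarbenium ion); silyl ethers, oxirane and olefins should be tolerated under buffered conditions.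

**Step 10**
Reactants: 13 (2E,4S,6E,8S)-6-methyl-9-[(2R,3R)-2-methyl-3-[(triethylsilyloxy)methyl]oxiran-2-yl]-8-(triethylsilyloxy)nona-2,6-dien-4-ol; 14 2-(bromomethyl)acrylic acid
Product: 15 (2E,4S,6E,8S)-6-methyl-9-[(2R,3R)-2-methyl-3-[(triethylsilyloxy)methyl]oxiran-2-yl]-8-(triethylsilyloxy)nona-2,6-dien-4-yl 2-(bromomethyl)acrylate
Conditions: DCC, DMAP (5 mol %), CH2Cl2, −20 to 0 °C
Reagents that add atoms: none
Why: Steglich esterification of the secondary allylic alcohol at low temperature, with retention at C8; acyl transfer should outpace the reversible addition of DMAP to the bromomethyl acrylate.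

**Step 11**
Reactants: 15 (2E,4S,6E,8S)-6-methyl-9-[(2R,3R)-2-methyl-3-[(triethylsilyloxy)methyl]oxiran-2-yl]-8-(triethylsilyloxy)nona-2,6-dien-4-yl 2-(bromomethyl)acrylate
Product: 16 (5S)-3-(bromomethyl)-5-[(2E,4S)-2-methyl-5-[(2R,3R)-2-methyl-3-[(triethylsilyloxy)methyl]oxiran-2-yl]-4-(triethylsilyloxy)pent-2-en-1-yl]furan-2(5H)-one
Conditions: second-generation Hoveyda–Grubbs catalyst (10 mol %), toluene (0.005 M), 80 °C, argon sparge
Reagents that add atoms: none
Why: Ring-closing olefin metathesis between the propenyl group and the 1,1-disubstituted acrylate forms the C7=C11 bond of the butenolide with loss of propene; the trisubstituted olefin should not engage and the allylic bromide is carried into the ring intact.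

**Step 12**
Reactants: 16 (5S)-3-(bromomethyl)-5-[(2E,4S)-2-methyl-5-[(2R,3R)-2-methyl-3-[(triethylsilyloxy)methyl]oxiran-2-yl]-4-(triethylsilyloxy)pent-2-en-1-yl]furan-2(5H)-one
Product: 17 (5S)-3-(bromomethyl)-5-[(2E,4S)-4-hydroxy-5-[(2R,3R)-3-(hydroxymethyl)-2-methyloxiran-2-yl]-2-methylpent-2-en-1-yl]furan-2(5H)-one
Conditions: Et3N·3HF, THF, 0 °C to rt
Reagents that add atoms: none
Why: Fluoride-mediated cleavage of both triethylsilyl ethers under mildly acidic, non-nucleophilic conditions that should spare the oxirane, the allylic bromide and the base-sensitive C8–H of the butenolide.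

**Step 13**
Reactants: 17 (5S)-3-(bromomethyl)-5-[(2E,4S)-4-hydroxy-5-[(2R,3R)-3-(hydroxymethyl)-2-methyloxiran-2-yl]-2-methylpent-2-en-1-yl]furan-2(5H)-one
Product: 18 (2S,3R)-3-[(2S,3E)-5-[(2S)-4-(bromomethyl)-5-oxo-2,5-dihydrofuran-2-yl]-2-hydroxy-4-methylpent-3-en-1-yl]-3-methyloxirane-2-carbaldehyde
Conditions: TEMPO (0.2 equiv), PhI(OAc)2 (1.1 equiv), CH2Cl2, 0 °C to rt
Reagents that add atoms: none
Why: Oxoammonium (TEMPO) oxidation, sterically selective for the primary alcohol over the hindered allylic C2 carbinol, should give the epoxy aldehyde; lactol formation is impossible because C3 and C6 are trans on the oxirane.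

**Step 14**
Reactants: 18 (2S,3R)-3-[(2S,3E)-5-[(2S)-4-(bromomethyl)-5-oxo-2,5-dihydrofuran-2-yl]-2-hydroxy-4-methylpent-3-en-1-yl]-3-methyloxirane-2-carbaldehyde
Product: 20 (1(10)E,2S,4R,5R,6S,7S,8S)-4,5-epoxy-2,6-dihydroxygermacra-1(10),11(13)-dien-12,8-olide, via allylchromium 19 (not isolated)
Conditions: CrCl2 (10 equiv), THF, syringe-pump addition of 18 (final 0.002 M), rt; aqueous NH4Cl work-up
Reagents that add atoms: none
Why: Two equivalents of CrCl2 (divalent chromium) reduce the C13–Br bond to a trivalent allylchromium species, which adds through its γ-carbon C7 to the aldehyde C6 in a six-membered chair (Zimmerman–Traxler) transition state with transposition of the double bond to C11=C13, so the exocyclic methylene lactone is unveiled as the ring closes. The closest known reaction type is the Nozaki–Hiyama (Barbier-type) allylation of aldehydes with 3-(bromomethyl)furan-2(5H)-ones and its use as a medium-ring macrocyclization with 2-(bromomethyl)acrylates. The ten-membered carbocycle is closed by a 10-exo-trig attack on the carbonyl, forming C6–C7. C7 should be set by attack on the butenolide face opposite the C8–C9 bond (7,8-trans, 7S), and C6 by the ring-locked allyl geometry: C8 is trans to C13 and pseudo-equatorial in the chair, and with C5 equatorial this gives the 6,7-anti carbinol (6S). The step needs γ- over α-attack (inherent to the closed transition state), ring closure over oligomerization (high dilution, slow addition) and the correct aldehyde face; for the latter the crown-like folding imposed by the (E)-C1=C10 olefin and the trans-oxirane, which places O6 on the outside of the ring, must override the weak Felkin–Anh bias of the epoxy aldehyde. The free C2 hydroxyl, the oxirane and the lactone should be tolerated by the non-basic organochromium reagent.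

**Step 15**
Reactants: 20 (1(10)E,2S,4R,5R,6S,7S,8S)-4,5-epoxy-2,6-dihydroxygermacra-1(10),11(13)-dien-12,8-olide
Product: 21 (1(10)E,2S,4R,5R,6S,7R,8S)-2,6-diacetoxy-4,5-epoxygermacra-1(10),11(13)-dien-12,8-olide (CNP0270851.2)
Conditions: Ac2O, pyridine, DMAP (cat.), CH2Cl2, 0 °C to rt
Reagents that add atoms: acetic anhydride CC(=O)OC(C)=O
Why: DMAP-catalysed acetylation of the C2 and C6 hydroxyls with retention; the oxirane and the methylene lactone should be stable to these conditions.

**Compound list**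
1 | (E)-but-2-enal (crotonaldehyde) | C/C=C/C=O | starting material
2 | allenylboronic acid pinacol ester, 4,4,5,5-tetramethyl-2-(propa-1,2-dien-1-yl)-1,3,2-dioxaborolane | C=C=CB1OC(C)(C)C(C)(C)O1 | starting material
3 | (4S,5E)-hept-5-en-1-yn-4-ol | C/C=C/[C@@H](O)CC#C | intermediate
4 | (4S,5E)-4-[(4-methoxybenzyl)oxy]hept-5-en-1-yne | C/C=C/[C@@H](OCc1ccc(OC)cc1)CC#C | intermediate
5 | [(1E,4S,5E)-4-[(4-methoxybenzyl)oxy]-2-methylhepta-1,5-dien-1-yl]dimethylalane (not isolated) | C/C=C/[C@@H](OCc1ccc(OC)cc1)C/C(C)=C/[Al](C)C | intermediate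
6 | (2E,5S,6E)-5-[(4-methoxybenzyl)oxy]-3-methylocta-2,6-dien-1-ol | C/C=C/[C@@H](OCc1ccc(OC)cc1)C/C(C)=C/CO | intermediate
7 | (2E,5S,6E)-5-[(4-methoxybenzyl)oxy]-3-methylocta-2,6-dienal | C/C=C/[C@@H](OCc1ccc(OC)cc1)C/C(C)=C/C=O | intermediate
8 | (4S,5E,8S,9E)-8-[(4-methoxybenzyl)oxy]-6-methylundeca-5,9-dien-1-yn-4-ol | C/C=C/[C@@H](OCc1ccc(OC)cc1)C/C(C)=C/[C@@H](O)CC#C | intermediate
9 | C5-alkenyl(dimethyl)alane of 8 carrying the C2 O-dimethylaluminium alkoxide (not isolated) | C/C=C/[C@@H](OCc1ccc(OC)cc1)C/C(C)=C/[C@@H](O[Al](C)C)C/C(C)=C/[Al](C)C | intermediate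
10 | (2E,5S,6E,9S,10E)-9-[(4-methoxybenzyl)oxy]-3,7-dimethyldodeca-2,6,10-triene-1,5-diol | C/C=C/[C@@H](OCc1ccc(OC)cc1)C/C(C)=C/[C@@H](O)C/C(C)=C/CO | intermediate
11 | (2S,3E,6S,7E)-1-[(2R,3R)-3-(hydroxymethyl)-2-methyloxiran-2-yl]-6-[(4-methoxybenzyl)oxy]-4-methylnona-3,7-dien-2-ol | C/C=C/[C@@H](OCc1ccc(OC)cc1)C/C(C)=C/[C@@H](O)C[C@@]1(C)O[C@@H]1CO | intermediate
12 | (2R,3R)-2-methyl-2-[(2S,3E,6S,7E)-6-[(4-methoxybenzyl)oxy]-4-methyl-2-(triethylsilyloxy)nona-3,7-dien-1-yl]-3-[(triethylsilyloxy)methyl]oxirane | C/C=C/[C@@H](OCc1ccc(OC)cc1)C/C(C)=C/[C@@H](O[Si](CC)(CC)CC)C[C@@]1(C)O[C@@H]1CO[Si](CC)(CC)CC | intermediate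
13 | (2E,4S,6E,8S)-6-methyl-9-[(2R,3R)-2-methyl-3-[(triethylsilyloxy)methyl]oxiran-2-yl]-8-(triethylsilyloxy)nona-2,6-dien-4-ol | C/C=C/[C@@H](O)C/C(C)=C/[C@@H](O[Si](CC)(CC)CC)C[C@@]1(C)O[C@@H]1CO[Si](CC)(CC)CC | intermediate
14 | 2-(bromomethyl)acrylic acid | C=C(CBr)C(=O)O | starting material
15 | (2E,4S,6E,8S)-6-methyl-9-[(2R,3R)-2-methyl-3-[(triethylsilyloxy)methyl]oxiran-2-yl]-8-(triethylsilyloxy)nona-2,6-dien-4-yl 2-(bromomethyl)acrylate | C/C=C/[C@@H](OC(=O)C(=C)CBr)C/C(C)=C/[C@@H](O[Si](CC)(CC)CC)C[C@@]1(C)O[C@@H]1CO[Si](CC)(CC)CC | intermediate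
16 | (5S)-3-(bromomethyl)-5-[(2E,4S)-2-methyl-5-[(2R,3R)-2-methyl-3-[(triethylsilyloxy)methyl]oxiran-2-yl]-4-(triethylsilyloxy)pent-2-en-1-yl]furan-2(5H)-one | O=C1O[C@@H](C/C(C)=C/[C@@H](O[Si](CC)(CC)CC)C[C@@]2(C)O[C@@H]2CO[Si](CC)(CC)CC)C=C1CBr | intermediate
17 | (5S)-3-(bromomethyl)-5-[(2E,4S)-4-hydroxy-5-[(2R,3R)-3-(hydroxymethyl)-2-methyloxiran-2-yl]-2-methylpent-2-en-1-yl]furan-2(5H)-one | O=C1O[C@@H](C/C(C)=C/[C@@H](O)C[C@@]2(C)O[C@@H]2CO)C=C1CBr | intermediate
18 | (2S,3R)-3-[(2S,3E)-5-[(2S)-4-(bromomethyl)-5-oxo-2,5-dihydrofuran-2-yl]-2-hydroxy-4-methylpent-3-en-1-yl]-3-methyloxirane-2-carbaldehyde | O=C1O[C@@H](C/C(C)=C/[C@@H](O)C[C@@]2(C)O[C@@H]2C=O)C=C1CBr | intermediate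
19 | C13 allylchromium dichloride derived from 18 (trivalent chromium, not isolated) | O=C1O[C@@H](C/C(C)=C/[C@@H](O)C[C@@]2(C)O[C@@H]2C=O)C=C1C[Cr](Cl)Cl | intermediate
20 | (1(10)E,2S,4R,5R,6S,7S,8S)-4,5-epoxy-2,6-dihydroxygermacra-1(10),11(13)-dien-12,8-olide | C=C1C(=O)O[C@H]2C/C(C)=C/[C@@H](O)C[C@@]3(C)O[C@@H]3[C@@H](O)[C@H]12 | intermediate
21 | (1(10)E,2S,4R,5R,6S,7R,8S)-2,6-diacetoxy-4,5-epoxygermacra-1(10),11(13)-dien-12,8-olide (CNP0270851.2) | C=C1C(=O)O[C@H]2C/C(C)=C/[C@@H](OC(C)=O)C[C@@]3(C)O[C@@H]3[C@@H](OC(C)=O)[C@H]12 | target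

**Step count.** Total: 15 steps. Longest linear sequence: 15 steps (1 to 21).

**Steps most likely to fail, with fallbacks**

Step 14. Intermolecular allylation (oligomers), loss of facial control at C6/C7 in the chromium transition state, or reductive opening of the epoxy aldehyde by CrCl2 may compete with ring closure. The fallback sets out from 18. The allylic bromide would be converted with B2pin2 under Pd2(dba)3 catalysis (zerovalent palladium) in toluene–DMSO into the allylboronate (2S,3R)-3-[(2S,3E)-2-hydroxy-4-methyl-5-[(2S)-5-oxo-4-[(4,4,5,5-tetramethyl-1,3,2-dioxaborolan-2-yl)methyl]-2,5-dihydrofuran-2-yl]pent-3-en-1-yl]-3-methyloxirane-2-carbaldehyde F1, with boron at the less hindered terminus C13. On warming at high dilution F1 should close by a metal-free intramolecular allylboration through a tighter chair transition state of the same anti sense. Hydrolytic work-up brings the route back at 20.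

Step 11. Slow closure onto the hindered, electron-poor 1,1-disubstituted olefin and decomposition of the ruthenium carbene by the labile allylic bromide may stall the metathesis. The fallback sets out from 13. Esterification with 2-(chloromethyl)acrylic acid (DCC, DMAP) would give (2E,4S,6E,8S)-6-methyl-9-[(2R,3R)-2-methyl-3-[(triethylsilyloxy)methyl]oxiran-2-yl]-8-(triethylsilyloxy)nona-2,6-dien-4-yl 2-(chloromethyl)acrylate F2. The more robust allylic chloride should survive ring-closing metathesis to (5S)-3-(chloromethyl)-5-[(2E,4S)-2-methyl-5-[(2R,3R)-2-methyl-3-[(triethylsilyloxy)methyl]oxiran-2-yl]-4-(triethylsilyloxy)pent-2-en-1-yl]furan-2(5H)-one F3. Halide exchange with LiBr in acetone, which installs the bromide only after the ring is made, brings the route back at 16.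

Step 13. Over-oxidation of the allylic C2 carbinol to the enone may compete with oxidation of the primary alcohol. The fallback sets out from 16 and keeps O2 silylated through oxidation and cyclization. The primary silyl ether alone would be cleaved (PPTS, MeOH–CH2Cl2, −20 °C) to (5S)-3-(bromomethyl)-5-[(2E,4S)-5-[(2R,3R)-3-(hydroxymethyl)-2-methyloxiran-2-yl]-2-methyl-4-(triethylsilyloxy)pent-2-en-1-yl]furan-2(5H)-one F4. Dess–Martin oxidation should then give the 2-O-triethylsilyl ether of 18, (2S,3R)-3-[(2S,3E)-5-[(2S)-4-(bromomethyl)-5-oxo-2,5-dihydrofuran-2-yl]-4-methyl-2-(triethylsilyloxy)pent-3-en-1-yl]-3-methyloxirane-2-carbaldehyde F5. CrCl2 macrocyclization as in step 14 would give the 2-O-triethylsilyl ether of 20, (1(10)E,2S,4R,5R,6S,7S,8S)-4,5-epoxy-6-hydroxy-2-(triethylsilyloxy)germacra-1(10),11(13)-dien-12,8-olide F6. Desilylation with Et3N·3HF brings the route back at 20.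

**Further compounds**
F1 | step 14 | (2S,3R)-3-[(2S,3E)-2-hydroxy-4-methyl-5-[(2S)-5-oxo-4-[(4,4,5,5-tetramethyl-1,3,2-dioxaborolan-2-yl)methyl]-2,5-dihydrofuran-2-yl]pent-3-en-1-yl]-3-methyloxirane-2-carbaldehyde | O=C1O[C@@H](C/C(C)=C/[C@@H](O)C[C@@]2(C)O[C@@H]2C=O)C=C1CB1OC(C)(C)C(C)(C)O1
F2 | step 11 | (2E,4S,6E,8S)-6-methyl-9-[(2R,3R)-2-methyl-3-[(triethylsilyloxy)methyl]oxiran-2-yl]-8-(triethylsilyloxy)nona-2,6-dien-4-yl 2-(chloromethyl)acrylate | C/C=C/[C@@H](OC(=O)C(=C)CCl)C/C(C)=C/[C@@H](O[Si](CC)(CC)CC)C[C@@]1(C)O[C@@H]1CO[Si](CC)(CC)CC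
F3 | step 11 | (5S)-3-(chloromethyl)-5-[(2E,4S)-2-methyl-5-[(2R,3R)-2-methyl-3-[(triethylsilyloxy)methyl]oxiran-2-yl]-4-(triethylsilyloxy)pent-2-en-1-yl]furan-2(5H)-one | O=C1O[C@@H](C/C(C)=C/[C@@H](O[Si](CC)(CC)CC)C[C@@]2(C)O[C@@H]2CO[Si](CC)(CC)CC)C=C1CCl
F4 | step 13 | (5S)-3-(bromomethyl)-5-[(2E,4S)-5-[(2R,3R)-3-(hydroxymethyl)-2-methyloxiran-2-yl]-2-methyl-4-(triethylsilyloxy)pent-2-en-1-yl]furan-2(5H)-one | O=C1O[C@@H](C/C(C)=C/[C@@H](O[Si](CC)(CC)CC)C[C@@]2(C)O[C@@H]2CO)C=C1CBr
F5 | step 13 | (2S,3R)-3-[(2S,3E)-5-[(2S)-4-(bromomethyl)-5-oxo-2,5-dihydrofuran-2-yl]-4-methyl-2-(triethylsilyloxy)pent-3-en-1-yl]-3-methyloxirane-2-carbaldehyde | O=C1O[C@@H](C/C(C)=C/[C@@H](O[Si](CC)(CC)CC)C[C@@]2(C)O[C@@H]2C=O)C=C1CBr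
F6 | step 13 | (1(10)E,2S,4R,5R,6S,7S,8S)-4,5-epoxy-6-hydroxy-2-(triethylsilyloxy)germacra-1(10),11(13)-dien-12,8-olide | C=C1C(=O)O[C@H]2C/C(C)=C/[C@@H](O[Si](CC)(CC)CC)C[C@@]3(C)O[C@@H]3[C@@H](O)[C@H]12
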